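## Retrosynthetic overview

- **Feature:** the ester carbonyl carbon C1 is a single carbon. On one side it bonds to C2 of a fully unbranched chain (C2–C36, n-C35H71). On the other it bonds to the oxygen of the OCH2CH2 arm on the para-hydroxyphenyl ring. C1 with its oxygen therefore corresponds to carbon monoxide.
- **Key disconnection:** C1–C2 and C1–O are cut together, giving a linear C35 olefin, CO and tyrosol. The position of the double bond is free, because a chain-walking palladium hydride carbonylates only at a chain end and both ends of the hydrocarbon are alike.
- **Olefin:** the symmetric C35 ketone stearone is reduced and dehydrated. Its two alpha-methylene groups are equivalent, so only one primary olefin can form.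
- **Rings and stereocentres:** no ring is formed, since the only ring (the benzene ring) is bought with tyrosol. The target has no stereocentre.

Key step: step 3

Remark on the chemistry: the C35 olefin is drawn as the 17-ene. Double-bond isomers formed alongside it are equally competent feed for the carbonylation and are not separated.

## Route

Step 1
Reactants: 1 stearone (pentatriacontan-18-one)
Product: 2 pentatriacontan-18-ol
Conditions: NaBH4 (1 equiv), THF/EtOH 4:1, 60 °C; then H2O, crystallisation on cooling
Reagents that add atoms: none
Why: Borohydride reduction of a dialkyl ketone; hot THF keeps the waxy ketone in solution, and the carbinol carbon carries two identical heptadecyl groups, so no stereocentre arises.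

Step 2
Reactants: 2 pentatriacontan-18-ol
Product: 3 pentatriacont-17-ene (E/Z mixture)
Conditions: p-TsOH·H2O (5 mol %), neat melt, 170 °C, slow N2 stream to carry off water; then hot heptane, short plug of basic alumina
Reagents that add atoms: none
Why: Acid-catalysed E1 dehydration of a secondary alcohol; both beta-methylene groups are equivalent, so loss of water gives the 17-ene, and any E/Z scatter or acid-induced double-bond migration is harmless because step 3 equilibrates all isomers.

Step 3
Reactants: 3 pentatriacont-17-ene (E/Z mixture); 4 carbon monoxide; 5 tyrosol
Product: 7 p-hydroxyphenethyl hexatriacontanoate, via pentatriacont-1-ene 6 (not isolated)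
Conditions: Pd(OAc)2 (2 mol %), 1,2-bis(di-tert-butylphosphinomethyl)benzene (dtbpx, 8 mol %), MeSO3H (16 mol %), CO (20 bar), 5 (3 equiv), toluene/1,4-dioxane 1:1, 95 °C, 72 h, autoclave; warm water wash, short silica column (heptane, then heptane/EtOAc), recrystallisation from EtOAc/heptane
Reagents that add atoms: carbon monoxide 4, [C-]#[O+]; tyrosol 5, OCCc1ccc(O)cc1
Why: Pd(OAc)2, the bulky diphosphine and MeSO3H give a cationic divalent palladium hydride that adds to the olefin and beta-hydride-eliminates again many times, so the double bond travels along the unbranched chain and the terminal isomer 6 and its n-pentatriacontyl palladium species are continually replenished. CO insertion is reversible for all alkyls, but the four tert-butyl groups leave room for the rate-determining alcoholysis only at the unbranched acyl, so under Curtin–Hammett conditions the whole isomer pool drains through hexatriacontanoyl palladium; insertion makes C1–C2, and attack of the CH2OH oxygen of 5 makes C1–O and returns the hydride. The closest known reaction type is the isomerising alkoxycarbonylation of internal fatty olefins (oleate, erucate, internal alkenes, and cardanol-type alkenylphenols with the phenol left free) with this same catalyst, which is also known with alcohols other than methanol. No ring is closed and no stereocentre is made, and the E/Z and positional make-up of 3 is erased during the walk. Regioselectivity (linear against branched ester) rests on ligand bulk and on the substrate being a plain hydrocarbon with two indistinguishable termini, so carbonylation at either one gives the same acyl group. Chemoselectivity (aliphatic OH against phenol OH and against ring alkylation) rests on the higher nucleophilicity of the neutral primary alcohol, on the excess of 5, on the lability of any aryl ester towards that excess, and on the acid being held largely as the phosphonium salt of the surplus ligand.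

## Compound list

1 | stearone (pentatriacontan-18-one) | CCCCCCCCCCCCCCCCCC(=O)CCCCCCCCCCCCCCCCC | starting material
2 | pentatriacontan-18-ol | CCCCCCCCCCCCCCCCCC(O)CCCCCCCCCCCCCCCCC | intermediate
3 | pentatriacont-17-ene (E/Z mixture, geometry not defined) | CCCCCCCCCCCCCCCCCC=CCCCCCCCCCCCCCCCC | intermediate
4 | carbon monoxide | [C-]#[O+] | starting material
5 | tyrosol, 2-(4-hydroxyphenyl)ethanol | OCCc1ccc(O)cc1 | starting material
6 | pentatriacont-1-ene (formed in the flask by chain walking, not isolated) | C=CCCCCCCCCCCCCCCCCCCCCCCCCCCCCCCCCCC | intermediate
7 | p-hydroxyphenethyl hexatriacontanoate = 2-(4-hydroxyphenyl)ethyl hexatriacontanoate | CCCCCCCCCCCCCCCCCCCCCCCCCCCCCCCCCCCC(=O)OCCc1ccc(O)cc1 | target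

## Step count and risks

Total step count: 3. Longest linear sequence: 3 steps (1 → 2 → 3 → 7).

**Step 3 (key step).**
- **Risk:** alcoholysis of the acyl palladium species by a diluted, near-stoichiometric alcohol may be too slow. The catalyst could then decay to palladium metal before the long walk from the chain centre has been drained. The free phenol may also take part through O-acylation or ring alkylation.
- **Fallback:** this sets out from 3 (with 4) and uncouples the carbonylation from the esterification with tyrosol.
  - The olefin is carbonylated with the same catalyst in methanol/toluene. Methanol is then in large excess, as in the best-established form of the reaction, and the product is methyl hexatriacontanoate F1, which is recrystallised.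
  - F1 is then transesterified with an excess of 5 under p-TsOH catalysis in refluxing toluene, with methanol taken up by 4 Å molecular sieves. In this equilibrium process only the aliphatic hydroxyl should be acylated, because aryl esters are thermodynamically disfavoured.
  - The route is rejoined at 7.

**Step 2.**
- **Risk:** loss of water may be incomplete, with build-up of the di-sec-alkyl ether. Acid-induced oligomerisation or skeletal branching of the olefin may occur in the hot melt, and branching would be carried through into branched esters.
- **Fallback:** this sets out from 2 and replaces the cationic dehydration by activation and base-induced E2 elimination.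
  - MsCl/Et3N in warm THF should give pentatriacontan-18-yl methanesulfonate F2.
  - F2 is treated with KOtBu in THF/toluene at 60 °C. The two beta-methylene groups are equivalent, so only the 17-ene can result, and no carbocation is involved.
  - The route is rejoined at 3.

**Step 1.**
- **Risk:** the ketone may crystallise out of the medium while borohydride is consumed by the ethanol. Conversion would then be incomplete, and ketone and alcohol are two waxy solids of similar solubility that are hard to separate.
- **Fallback:** this sets out from 1 and bypasses the alcohol by a Shapiro reaction.
  - TsNHNH2 in refluxing EtOH/toluene should give stearone p-toluenesulfonylhydrazone F3.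
  - n-BuLi (2.5 equiv) in THF/TMEDA from 0 °C to room temperature forms the dianion. It loses sulfinate and dinitrogen to give pentatriacont-17-en-18-yllithium F4, which is quenched with water.
  - The route is rejoined at 3, so that 2 and step 2 are skipped.

## Further compounds

F1 | step 3 | methyl hexatriacontanoate | CCCCCCCCCCCCCCCCCCCCCCCCCCCCCCCCCCCC(=O)OC
F2 | step 2 | pentatriacontan-18-yl methanesulfonate | CCCCCCCCCCCCCCCCCC(OS(C)(=O)=O)CCCCCCCCCCCCCCCCC
F3 | step 1 | stearone p-toluenesulfonylhydrazone | CCCCCCCCCCCCCCCCCC(=NNS(=O)(=O)c1ccc(C)cc1)CCCCCCCCCCCCCCCCC
F4 | step 1 | pentatriacont-17-en-18-yllithium | [Li]C(CCCCCCCCCCCCCCCCC)=CCCCCCCCCCCCCCCCC
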